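**Retrosynthetic overview**

- The target comes from a bicyclic vinylogous ester by hydride reduction and mild acid (reductive 1,3-carbonyl transposition). This opens the furan ring, frees the C-7 hydroxyl, forms the enone and removes one extra ring oxygen.
- That hexahydrobenzofuranone comes from conjugate reduction of a burchellin-type dihydrobenzofuranone dienone, which sets C-3′.
- The dienone comes from an acid-promoted carbon-to-oxygen shift of the benzylic carbon in a guianin-type bicyclo[3.2.1]octenedione, with the cis aryl/methyl pair kept.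
- The bicyclooctenedione comes from an enantioselective cationic [5+2] cycloaddition of the methoxy-quinonium ion of 2-allyl-4,4,5-trimethoxycyclohexadienone with (Z)-methylisoeugenol, which sets C-7, C-8 and C-1′.
- Ring order: bicyclo[3.2.1]octane first, then the dihydrofuran ring by the shift, then the furan ring is opened; the cyclohexenone is the old ring of 3,4-dimethoxyphenol.

Assumption 1: the presumed biosynthesis is oxidative coupling of a propenylbenzene with an oxidised allylphenol by cationic [5+2] cycloaddition to a bicyclo[3.2.1]octanoid, its shift to a hydrobenzofuranoid, and opening of the furan ring to the 7-hydroxy enone.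

Assumption 2: the sense of induction of the chiral acid in step 5 cannot be predicted; it is to be established on the first run.

Atom labels used below: C-7 = benzylic carbinol carbon, C-8 = CH(CH3), C-1′ = quaternary ring carbon, C-2′ = ring CH2, C-3′ = ring CH(OMe), C-4′/C-5′ = enone CH=CH, C-6′ = ring carbonyl carbon.

**Route**

Step 1
Reactants: 1 3,4-dimethoxyphenol; 2 allyl bromide
Product: 3 4-(allyloxy)-1,2-dimethoxybenzene
Conditions: K2CO3, acetone, reflux
Reagents that add atoms: allyl bromide (2), C=CCBr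
Why: Williamson ether synthesis (SN2 of the phenoxide on allyl bromide); no stereocentre is formed.

Step 2
Reactants: 3 4-(allyloxy)-1,2-dimethoxybenzene
Product: 4 2-allyl-4,5-dimethoxyphenol
Conditions: N,N-diethylaniline, 190 °C
Reagents that add atoms: none
Why: aromatic Claisen [3,3] rearrangement to the less hindered ortho carbon (not the one flanked by OMe), followed by tautomerisation.

Step 3
Reactants: 4 2-allyl-4,5-dimethoxyphenol
Product: 5 2-allyl-4,4,5-trimethoxycyclohexa-2,5-dien-1-one
Conditions: PhI(OAc)2, MeOH, 0 °C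
Reagents that add atoms: methanol, CO
Why: oxidative dearomatisation of a para-methoxyphenol; methanol traps the phenoxonium ion at the para carbon to give the para-quinone monoketal.

Step 4
Reactants: 6 1,2-dimethoxy-4-[(1E)-prop-1-en-1-yl]benzene ((E)-methylisoeugenol)
Product: 7 1,2-dimethoxy-4-[(1Z)-prop-1-en-1-yl]benzene ((Z)-methylisoeugenol)
Conditions: fac-Ir(ppy)3 (ppy = 2-phenylpyridinato, C11H8N; 1 mol %), MeCN, blue LEDs, rt; AgNO3–SiO2 chromatography
Reagents that add atoms: none
Why: triplet-sensitised contra-thermodynamic E-to-Z isomerisation; the twisted Z isomer is the poorer energy acceptor and accumulates, and the E isomer must be removed because it would give the C-8 epimeric series.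

Step 5
Reactants: 5 2-allyl-4,4,5-trimethoxycyclohexa-2,5-dien-1-one; 7 (Z)-methylisoeugenol
Product: 10 (2S,3R,3aR)-3a-allyl-2-(3,4-dimethoxyphenyl)-5-methoxy-3-methyl-3,3a-dihydro-1-benzofuran-6(2H)-one, via bicyclo[3.2.1]octenone dimethyl ketal 8 (not isolated), via bicyclo[3.2.1]octenedione 9 (not isolated)
Conditions: 3,3′-bis(2,4,6-triisopropylphenyl)-1,1′-bi-2-naphthol N-triflylphosphoramide (10 mol %, enantiomer chosen to give (2S,3R,3aR)-10), CH2Cl2, −78 to −40 °C; then CF3SO3H (20 mol %), H2O (2 equiv), −40 to 0 °C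
Reagents that add atoms: water, O
Why: Proposed new method: the chiral acid ionises the ketal to a methoxy-quinonium ion paired with its chiral anion, and the Z-alkene adds by a concerted, suprafacial cationic [5+2] cycloaddition; C-8 bonds to the allyl-bearing terminus C-1′ because the other terminus is made nucleophilic by the neighbouring OMe and closes on C-7, the Z geometry gives cis aryl/methyl, the aryl-endo approach puts the methyl trans to allyl, and the anion selects the face (absolute configuration); the oxocarbenium adduct is caught by the released methanol as ketal 8, aqueous CF3SO3H hydrolyses it to 9 and ionises the C-5′–C-7 bond, and the enol oxygen on C-6′ recloses on the same face under kinetic control (quench as soon as 9 is gone) to keep the cis pair. Closest known reaction types: the racemic acid-catalysed quinone monoketal–propenylbenzene [5+2] cycloaddition and bicyclooctanoid-to-hydrobenzofuranoid shift of guianin/burchellin neolignans, and chiral-counteranion catalysis of oxocarbenium cycloadditions.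

Step 6
Reactants: 10 (2S,3R,3aR)-3a-allyl-2-(3,4-dimethoxyphenyl)-5-methoxy-3-methyl-3,3a-dihydro-1-benzofuran-6(2H)-one
Product: 11 (2S,3R,3aS,5S)-3a-allyl-2-(3,4-dimethoxyphenyl)-5-methoxy-3-methyl-3,3a,4,5-tetrahydro-1-benzofuran-6(2H)-one
Conditions: Cu(OAc)2·H2O (5 mol %), 1,2-bis(diphenylphosphino)benzene (5 mol %), (EtO)2MeSiH, t-BuOH, toluene, rt; then DBU (cat.)
Reagents that add atoms: none
Why: copper hydride conjugate reduction (Stryker type) delivers hydride to C-2′ of the α-methoxy enone only, since the vinylogous ester and the allyl group are inert; protonation at C-3′ and base equilibration place OMe equatorial, cis to C-8 and trans to allyl (5S).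

Step 7
Reactants: 11 (2S,3R,3aS,5S)-3a-allyl-2-(3,4-dimethoxyphenyl)-5-methoxy-3-methyl-3,3a,4,5-tetrahydro-1-benzofuran-6(2H)-one
Product: 13 (4S,6S)-6-allyl-6-[(1S,2R)-1-(3,4-dimethoxyphenyl)-1-hydroxypropan-2-yl]-4-methoxycyclohex-2-en-1-one (CNP0138111.1), via allylic alcohol 12 (not isolated)
Conditions: i-Bu2AlH, CH2Cl2, −78 °C; then 0.5 M aq. oxalic acid, THF, 0 °C
Reagents that add atoms: water, O
Why: Stork–Danheiser reductive 1,3-carbonyl transposition; 1,2-reduction of the vinylogous ester carbonyl, acid ionisation to the alkoxy-allyl cation, water addition at C-6′ and hemiketal collapse break the C-6′–O bond, so the C-7–O bond is never broken and all four stereocentres are kept.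

**Compound list**

1 | 3,4-dimethoxyphenol | COc1ccc(O)cc1OC | starting material
2 | allyl bromide | C=CCBr | starting material
3 | 4-(allyloxy)-1,2-dimethoxybenzene | C=CCOc1ccc(OC)c(OC)c1 | intermediate
4 | 2-allyl-4,5-dimethoxyphenol | C=CCc1cc(OC)c(OC)cc1O | intermediate
5 | 2-allyl-4,4,5-trimethoxycyclohexa-2,5-dien-1-one | C=CCC1=CC(OC)(OC)C(OC)=CC1=O | intermediate
6 | 1,2-dimethoxy-4-[(1E)-prop-1-en-1-yl]benzene | C/C=C/c1ccc(OC)c(OC)c1 | starting material
7 | 1,2-dimethoxy-4-[(1Z)-prop-1-en-1-yl]benzene | C/C=C\c1ccc(OC)c(OC)c1 | intermediate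
8 | (1R,5R,6S,7R)-5-allyl-7-(3,4-dimethoxyphenyl)-2,2,3-trimethoxy-6-methylbicyclo[3.2.1]oct-3-en-8-one (6-endo-methyl, 7-endo-aryl; not isolated) | C=CC[C@@]12C=C(OC)C(OC)(OC)[C@@H](C1=O)[C@H](c1ccc(OC)c(OC)c1)[C@@H]2C | intermediate
9 | (1R,5R,6S,7R)-5-allyl-7-(3,4-dimethoxyphenyl)-3-methoxy-6-methylbicyclo[3.2.1]oct-3-ene-2,8-dione (6-endo-methyl, 7-endo-aryl; not isolated) | C=CC[C@@]12C=C(OC)C(=O)[C@@H](C1=O)[C@H](c1ccc(OC)c(OC)c1)[C@@H]2C | intermediate
10 | (2S,3R,3aR)-3a-allyl-2-(3,4-dimethoxyphenyl)-5-methoxy-3-methyl-3,3a-dihydro-1-benzofuran-6(2H)-one (aryl cis to methyl, methyl trans to allyl) | C=CC[C@@]12C=C(OC)C(=O)C=C1O[C@H](c1ccc(OC)c(OC)c1)[C@@H]2C | intermediate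
11 | (2S,3R,3aS,5S)-3a-allyl-2-(3,4-dimethoxyphenyl)-5-methoxy-3-methyl-3,3a,4,5-tetrahydro-1-benzofuran-6(2H)-one | C=CC[C@@]12C[C@H](OC)C(=O)C=C1O[C@H](c1ccc(OC)c(OC)c1)[C@@H]2C | intermediate
12 | (2S,3R,3aS,5S)-3a-allyl-2-(3,4-dimethoxyphenyl)-5-methoxy-3-methyl-2,3,3a,4,5,6-hexahydro-1-benzofuran-6-ol (C-6 epimers; not isolated) | C=CC[C@@]12C[C@H](OC)C(O)C=C1O[C@H](c1ccc(OC)c(OC)c1)[C@@H]2C | intermediate
13 | (4S,6S)-6-allyl-6-[(1S,2R)-1-(3,4-dimethoxyphenyl)-1-hydroxypropan-2-yl]-4-methoxycyclohex-2-en-1-one | C=CC[C@@]1([C@@H](C)[C@H](O)c2ccc(OC)c(OC)c2)C[C@H](OC)C=CC1=O | target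

**Step count**

Total: 7 steps. Longest linear sequence: 6 steps (1, 2, 3, 5, 6, 7).

**Three steps most likely to fail**

Step 5 is the weakest: the chiral acid may give low enantioselectivity or turn over poorly, and the shift must stay under kinetic control. The fallback sets out from 4 (with 7) and comes back at 9. Phenol 4 is oxidised with PhI(OAc)2 in wet MeCN to 2-allyl-5-methoxy-1,4-benzoquinone F1. F1 and 7 are combined at −78 °C in CH2Cl2 with a stoichiometric chiral titanium TADDOLate made from TiCl4, Ti(OiPr)4 and (4R,5R)-2,2-dimethyl-α,α,α′,α′-tetraphenyl-1,3-dioxolane-4,5-dimethanol. Titanium chelates the carbonyl oxygen next to the methoxy group, and the same [5+2] addition gives, after aqueous work-up, (1R,5R,6S,7R)-5-allyl-7-(3,4-dimethoxyphenyl)-3-hydroxy-6-methylbicyclo[3.2.1]oct-3-ene-2,8-dione F2. O-Methylation of this diosphenol with Me2SO4 and K2CO3 in acetone gives 9, which is carried to 10 by the CF3SO3H stage of step 5.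

Step 7 may ionise the very electron-rich benzylic C-7–O bond in the oxocarbenium intermediate, which would epimerise C-7, or lose methanol. The fallback sets out from 11 and comes back at 13 without any cation. LiOH in THF/H2O opens the vinylogous ester to (4S,6S)-4-allyl-4-[(1S,2R)-1-(3,4-dimethoxyphenyl)-1-hydroxypropan-2-yl]-6-methoxycyclohexane-1,3-dione F4. PhNTf2 and Et3N in CH2Cl2 sulfonylate the less hindered enolate oxygen (the one away from the quaternary carbon) to give (4S,6S)-4-allyl-4-[(1S,2R)-1-(3,4-dimethoxyphenyl)-1-hydroxypropan-2-yl]-6-methoxy-3-oxocyclohex-1-en-1-yl trifluoromethanesulfonate F5. Pd(OAc)2, PPh3, HCO2H and Bu3N in DMF at 60 °C then replace the triflate by hydrogen to give 13.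

Step 6 may be slow because C-2′ is next to the quaternary carbon and the dienone is cross-conjugated, and 1,2-reduction could compete. The fallback sets out from 9 and comes back at 11 by moving the reduction before the shift. Step 5 is stopped after its first stage and ketal 8 is hydrolysed on wet silica gel with pyridinium p-toluenesulfonate so that 9 is isolated. Its plain bridged enone is reduced with [(Ph3P)CuH]6 in benzene at rt to (1R,5S,6S,7R)-5-allyl-7-(3,4-dimethoxyphenyl)-3-methoxy-6-methylbicyclo[3.2.1]octane-2,8-dione F3 (C-3 epimers). CF3SO3H (20 mol %) in CH2Cl2 at 0 °C then effects the same carbon-to-oxygen shift, and DBU equilibration at C-3′ gives 11.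

**Further compounds**

F1 | step 5 | 2-allyl-5-methoxy-1,4-benzoquinone | C=CCC1=CC(=O)C(OC)=CC1=O
F2 | step 5 | (1R,5R,6S,7R)-5-allyl-7-(3,4-dimethoxyphenyl)-3-hydroxy-6-methylbicyclo[3.2.1]oct-3-ene-2,8-dione | C=CC[C@@]12C=C(O)C(=O)[C@@H](C1=O)[C@H](c1ccc(OC)c(OC)c1)[C@@H]2C
F3 | step 6 | (1R,5S,6S,7R)-5-allyl-7-(3,4-dimethoxyphenyl)-3-methoxy-6-methylbicyclo[3.2.1]octane-2,8-dione (C-3 epimers) | C=CC[C@@]12CC(OC)C(=O)[C@@H](C1=O)[C@H](c1ccc(OC)c(OC)c1)[C@@H]2C
F4 | step 7 | (4S,6S)-4-allyl-4-[(1S,2R)-1-(3,4-dimethoxyphenyl)-1-hydroxypropan-2-yl]-6-methoxycyclohexane-1,3-dione | C=CC[C@@]1([C@@H](C)[C@H](O)c2ccc(OC)c(OC)c2)C[C@H](OC)C(=O)CC1=O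
F5 | step 7 | (4S,6S)-4-allyl-4-[(1S,2R)-1-(3,4-dimethoxyphenyl)-1-hydroxypropan-2-yl]-6-methoxy-3-oxocyclohex-1-en-1-yl trifluoromethanesulfonate | C=CC[C@@]1([C@@H](C)[C@H](O)c2ccc(OC)c(OC)c2)C[C@H](OC)C(OS(=O)(=O)C(F)(F)F)=CC1=O
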